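Side-chain carbons are numbered C1′ (on the ring) to C15′. The chain is cut at C7′–C8′, between the methyl-bearing sp2 carbon of the C6′=C7′ alkene and the C8′ methylene. Because C8′–C9′ adjoins the C10′=C11′ alkene, C8′ can enter as the terminal carbon of a C8′=C9′–C10′=C11′ diene on a chiral 1,3-dioxane ring that masks the C11′ hydroxymethyl and C12′ (R) carbinol; C7′ enters as an (E)-alkenyl iodide on the dimethoxybenzene form of the quinone ring. In one pot 9-BBN hydroborates only the terminal vinyl group and palladium couples the homoallylic borane with retention, joining both halves with 6′E geometry. Acetal cleavage and oxidative demethylation then give the quinone.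

Key step: step 12

Remark: in step 10 the lithiated RAMP hydrazone is taken to follow the usual SAMP/RAMP topicity, which gives the 4R ketone; the SAMP hydrazone would give its enantiomer.

Step 1
Reactants: 1 4-methoxy-2-methylphenol
Product: 2 2-bromo-4-methoxy-6-methylphenol
Conditions: NBS, MeCN, 0 °C
Reagents that add atoms: N-bromosuccinimide, O=C1CCC(=O)N1Br
Why: Electrophilic aromatic bromination is directed by the free phenol to its only open ortho position, the para position being blocked by the methoxy group.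

Step 2
Reactants: 2 2-bromo-4-methoxy-6-methylphenol
Product: 3 1-bromo-2,5-dimethoxy-3-methylbenzene
Conditions: MeI, K2CO3, acetone, reflux
Reagents that add atoms: iodomethane, CI
Why: Williamson O-methylation of the phenoxide masks the hydroquinone as its dimethyl ether, which survives all organometallic steps and is unmasked oxidatively at the end.

Step 3
Reactants: 4 pent-3-yn-1-ol
Product: 5 5-bromopent-2-yne
Conditions: CBr4, PPh3, CH2Cl2, 0 °C
Reagents that add atoms: tetrabromomethane, BrC(Br)(Br)Br
Why: The Appel reaction converts the primary alcohol into the bromide by SN2 displacement of the oxyphosphonium group and leaves the internal alkyne untouched.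

Step 4
Reactants: 5 5-bromopent-2-yne; 6 ethyl but-2-ynoate
Product: 10 ethyl (2E)-3-methyloct-2-en-6-ynoate, via pent-3-ynylmagnesium bromide 7 (not isolated), via pent-3-ynylcopper 8 (not isolated), via alkenylcopper adduct 9 (not isolated)
Conditions: Mg, THF, rt; CuBr·SMe2, THF/Me2S, −40 °C; 6, −78 °C; then NH4Cl/MeOH, −78 °C
Reagents that add atoms: none
Why: Syn carbocupration (conjugate addition) of the organocopper reagent to the ynoate and protonation of the alkenylcopper at low temperature place the new chain trans to the ester, which sets the C2′=C3′ E geometry stereospecifically.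

Step 5
Reactants: 10 ethyl (2E)-3-methyloct-2-en-6-ynoate
Product: 11 (2E)-3-methyloct-2-en-6-yn-1-ol
Conditions: i-Bu2AlH, CH2Cl2, −78 to 0 °C; aq. KNaC4H4O6
Reagents that add atoms: none
Why: 1,2-Reduction of the enoate by the aluminium hydride gives the allylic alcohol, and the isolated internal alkyne is not hydroaluminated at this temperature.

Step 6
Reactants: 11 (2E)-3-methyloct-2-en-6-yn-1-ol
Product: 12 (2E)-1-bromo-3-methyloct-2-en-6-yne
Conditions: PBr3, Et2O, 0 °C
Reagents that add atoms: phosphorus tribromide, BrP(Br)Br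
Why: PBr3 converts the primary allylic alcohol into the primary allylic bromide with retention of the E alkene, as in the standard preparation of geranyl bromide.

Step 7
Reactants: 3 1-bromo-2,5-dimethoxy-3-methylbenzene; 12 (2E)-1-bromo-3-methyloct-2-en-6-yne
Product: 15 2,5-dimethoxy-1-methyl-3-[(2E)-3-methyloct-2-en-6-yn-1-yl]benzene, via aryllithium 13 (not isolated), via arylcopper 14 (not isolated)
Conditions: n-BuLi, THF, −78 °C; CuBr·SMe2, −78 to −40 °C; then 12, −78 to 0 °C
Reagents that add atoms: none
Why: Bromine–lithium exchange, transmetalation to the arylcopper and SN2 allylic substitution at the primary carbon of the allylic bromide form the aryl–C1′ bond with retention of the E alkene.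

Step 8
Reactants: 15 2,5-dimethoxy-1-methyl-3-[(2E)-3-methyloct-2-en-6-yn-1-yl]benzene
Product: 17 1-[(2E,6E)-7-iodo-3-methylocta-2,6-dien-1-yl]-2,5-dimethoxy-3-methylbenzene, via alkenylzirconocene chloride 16 (not isolated)
Conditions: Cp2Zr(H)Cl (excess), THF, 50 °C; then I2, THF, 0 °C
Reagents that add atoms: iodine, II
Why: Syn hydrozirconation of the 2-alkyne, equilibrated with excess Cp2Zr(H)Cl so that zirconium settles on the less hindered methyl-bearing carbon, followed by iodinolysis with retention should give the (E)-2-iodoalkene with iodine trans to the chain.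

Step 9
Reactants: 18 2,2-dimethyl-1,3-dioxan-5-one; 19 (R)-1-amino-2-(methoxymethyl)pyrrolidine (RAMP)
Product: 20 (2R)-N-(2,2-dimethyl-1,3-dioxan-5-ylidene)-2-(methoxymethyl)pyrrolidin-1-amine (RAMP hydrazone of 18)
Conditions: benzene, reflux, Dean–Stark
Reagents that add atoms: none
Why: Condensation of the ketone with the chiral hydrazine under azeotropic removal of water installs the auxiliary for the SAMP/RAMP hydrazone alkylation.

Step 10
Reactants: 20 RAMP hydrazone of 2,2-dimethyl-1,3-dioxan-5-one; 21 1-bromo-3-methylbut-2-ene (prenyl bromide)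
Product: 24 (4R)-2,2-dimethyl-4-(3-methylbut-2-en-1-yl)-1,3-dioxan-5-one, via lithium azaenolate 22 (not isolated), via alkylated hydrazone 23 (not isolated)
Conditions: t-BuLi, THF, −78 °C; 21, −100 °C to rt; then sat. aq. (CO2H)2, Et2O, rt
Reagents that add atoms: water, O
Why: In this SAMP/RAMP hydrazone alkylation the lithium azaenolate, rigidified by chelation to the methoxymethyl arm, is alkylated on its open face so that the auxiliary sets C4 (the later C12′) as R, and two-phase oxalic acid hydrolysis frees the ketone without racemisation or loss of the acetonide.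

Step 11
Reactants: 24 (4R)-2,2-dimethyl-4-(3-methylbut-2-en-1-yl)-1,3-dioxan-5-one; 25 allyltriphenylphosphonium bromide
Product: 27 (4R,5E)-2,2-dimethyl-4-(3-methylbut-2-en-1-yl)-5-(prop-2-en-1-ylidene)-1,3-dioxane, via allylidenetriphenylphosphorane 26 (not isolated)
Conditions: 25, NaN(SiMe3)2, THF, 0 °C; then 24, −78 °C to rt
Reagents that add atoms: none
Why: Wittig olefination of the activated α,α′-dioxygenated ketone with the weakly basic semi-stabilised allyl ylide should place the vinyl group anti to the substituted C4, avoiding allylic 1,3-strain with the prenyl group, to give the 5E diene without enolising the stereocentre.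

Step 12
Reactants: 27 (4R,5E)-2,2-dimethyl-4-(3-methylbut-2-en-1-yl)-5-(prop-2-en-1-ylidene)-1,3-dioxane; 17 1-[(2E,6E)-7-iodo-3-methylocta-2,6-dien-1-yl]-2,5-dimethoxy-3-methylbenzene
Product: 29 (4R,5E)-5-[(4E,8E)-10-(2,5-dimethoxy-3-methylphenyl)-4,8-dimethyldeca-4,8-dien-1-ylidene]-2,2-dimethyl-4-(3-methylbut-2-en-1-yl)-1,3-dioxane, via B-alkyl-9-BBN 28 (not isolated)
Conditions: 9-BBN (0.5 M in THF), 0 °C to rt; then 17, Pd(dppf)Cl2 (cat.), AsPh3, aq. Cs2CO3, DMF, rt
Reagents that add atoms: none
Why: 9-BBN adds by four-centre syn hydroboration only to the monosubstituted terminal alkene of the conjugated diene, with boron on the terminal carbon C8′, because the trisubstituted C10′=C11′ and C14′=C15′ alkenes are too hindered for this bulky borane, and the resulting borane is homoallylic and so not subject to allylic boron shifts. Base then forms the borate, which transfers its primary alkyl group to the alkenylpalladium iodide generated by oxidative addition of zerovalent palladium into the C7′–I bond, and reductive elimination forms the C7′–C8′ bond. The closest known reaction type is the B-alkyl Suzuki–Miyaura coupling of 9-BBN adducts with alkenyl iodides, including homoallyl–alkenyl couplings used to assemble 1,5-diene terpenoid chains. No ring is closed and no stereocentre is created: the 6′E geometry is that of the iodide, carried with retention through oxidative addition and reductive elimination, and the C12′ centre and the 10′E alkene are not touched. The step needs site selectivity in the hydroboration, secured by the steric bias of 9-BBN for the terminal CH2=CH of the diene, and transmetalation plus reductive elimination faster than β-hydride elimination of the alkylpalladium, secured by the wide-bite-angle dppf ligand with AsPh3 and aqueous Cs2CO3 in DMF at room temperature.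

Step 13
Reactants: 29 coupled acetonide
Product: 30 (2E,3R)-2-[(4E,8E)-10-(2,5-dimethoxy-3-methylphenyl)-4,8-dimethyldeca-4,8-dien-1-ylidene]-6-methylhept-5-ene-1,3-diol
Conditions: PPTS, MeOH/THF, rt
Reagents that add atoms: none
Why: Acid-catalysed transacetalisation with methanol removes the isopropylidene acetal under conditions too mild to ionise the allylic alcohols or to affect the aryl methyl ethers.

Step 14
Reactants: 30 dimethoxyarene diol
Product: 31 2-[(2E,6E,10E,12R)-12-hydroxy-11-(hydroxymethyl)-3,7,15-trimethylhexadeca-2,6,10,14-tetraen-1-yl]-6-methylcyclohexa-2,5-diene-1,4-dione (target)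
Conditions: (NH4)2Ce(NO3)6, MeCN/H2O, 0 °C
Reagents that add atoms: water, O
Why: Oxidative demethylation of the 1,4-dimethoxyarene by tetravalent cerium, with water attacking the arene radical cation, gives the para-quinone fast enough at 0 °C that the trisubstituted alkenes and the allylic diol should survive.

Compound list
1 | 4-methoxy-2-methylphenol | Cc1cc(OC)ccc1O | starting material
2 | 2-bromo-4-methoxy-6-methylphenol | Cc1cc(OC)cc(Br)c1O | intermediate
3 | 1-bromo-2,5-dimethoxy-3-methylbenzene | Cc1cc(OC)cc(Br)c1OC | intermediate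
4 | pent-3-yn-1-ol | CC#CCCO | starting material
5 | 5-bromopent-2-yne | CC#CCCBr | intermediate
6 | ethyl but-2-ynoate | CC#CC(=O)OCC | starting material
7 | pent-3-ynylmagnesium bromide | CC#CCC[Mg]Br | intermediate
8 | pent-3-ynylcopper | CC#CCC[Cu] | intermediate
9 | ethyl (2Z)-2-cuprio-3-methyloct-2-en-6-ynoate (alkenylcopper adduct) | CCOC(=O)/C([Cu])=C(\C)CCC#CC | intermediate
10 | ethyl (2E)-3-methyloct-2-en-6-ynoate | CCOC(=O)/C=C(\C)CCC#CC | intermediate
11 | (2E)-3-methyloct-2-en-6-yn-1-ol | CC#CCC/C(C)=C/CO | intermediate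
12 | (2E)-1-bromo-3-methyloct-2-en-6-yne | CC#CCC/C(C)=C/CBr | intermediate
13 | (2,5-dimethoxy-3-methylphenyl)lithium | [Li]c1cc(OC)cc(C)c1OC | intermediate
14 | (2,5-dimethoxy-3-methylphenyl)copper | [Cu]c1cc(OC)cc(C)c1OC | intermediate
15 | 2,5-dimethoxy-1-methyl-3-[(2E)-3-methyloct-2-en-6-yn-1-yl]benzene | CC#CCC/C(C)=C/Cc1cc(OC)cc(C)c1OC | intermediate
16 | chlorobis(cyclopentadienyl)zirconium (E)-alkenyl derived from 15, zirconium on the methyl-bearing carbon and trans to the chain | C/C(=C\CC/C(C)=C/Cc1cc(OC)cc(C)c1OC)[Zr](Cl)(C1C=CC=C1)C1C=CC=C1 | intermediate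
17 | 1-[(2E,6E)-7-iodo-3-methylocta-2,6-dien-1-yl]-2,5-dimethoxy-3-methylbenzene | C/C(I)=C\CC/C(C)=C/Cc1cc(OC)cc(C)c1OC | intermediate
18 | 2,2-dimethyl-1,3-dioxan-5-one | CC1(C)OCC(=O)CO1 | starting material
19 | (R)-1-amino-2-(methoxymethyl)pyrrolidine (RAMP) | COC[C@H]1CCCN1N | starting material
20 | (2R)-N-(2,2-dimethyl-1,3-dioxan-5-ylidene)-2-(methoxymethyl)pyrrolidin-1-amine | COC[C@H]1CCCN1N=C1COC(C)(C)OC1 | intermediate
21 | 1-bromo-3-methylbut-2-ene (prenyl bromide) | CC(C)=CCBr | starting material
22 | lithium azaenolate of 20 | COC[C@H]1CCCN1N([Li])C1=COC(C)(C)OC1 | intermediate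
23 | RAMP hydrazone of (4R)-2,2-dimethyl-4-(3-methylbut-2-en-1-yl)-1,3-dioxan-5-one (C=N geometry not defined) | COC[C@H]1CCCN1N=C1COC(C)(C)O[C@@H]1CC=C(C)C | intermediate
24 | (4R)-2,2-dimethyl-4-(3-methylbut-2-en-1-yl)-1,3-dioxan-5-one | CC(C)=CC[C@H]1OC(C)(C)OCC1=O | intermediate
25 | allyltriphenylphosphonium bromide | C=CC[P+](c1ccccc1)(c1ccccc1)c1ccccc1.[Br-] | starting material
26 | allylidenetriphenylphosphorane | C=CC=P(c1ccccc1)(c1ccccc1)c1ccccc1 | intermediate
27 | (4R,5E)-2,2-dimethyl-4-(3-methylbut-2-en-1-yl)-5-(prop-2-en-1-ylidene)-1,3-dioxane | CC(C)=CC[C@H]1OC(C)(C)OC/C1=C\C=C | intermediate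
28 | 9-{(3E)-3-[(4R)-2,2-dimethyl-4-(3-methylbut-2-en-1-yl)-1,3-dioxan-5-ylidene]propyl}-9-borabicyclo[3.3.1]nonane | CC(C)=CC[C@H]1OC(C)(C)OC/C1=C\CCB1C2CCCC1CCC2 | intermediate
29 | (4R,5E)-5-[(4E,8E)-10-(2,5-dimethoxy-3-methylphenyl)-4,8-dimethyldeca-4,8-dien-1-ylidene]-2,2-dimethyl-4-(3-methylbut-2-en-1-yl)-1,3-dioxane | CC(C)=CC[C@H]1OC(C)(C)OC/C1=C\CC/C(C)=C/CC/C(C)=C/Cc1cc(OC)cc(C)c1OC | intermediate
30 | (2E,3R)-2-[(4E,8E)-10-(2,5-dimethoxy-3-methylphenyl)-4,8-dimethyldeca-4,8-dien-1-ylidene]-6-methylhept-5-ene-1,3-diol | CC(C)=CC[C@@H](O)/C(=C/CC/C(C)=C/CC/C(C)=C/Cc1cc(OC)cc(C)c1OC)CO | intermediate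
31 | 2-[(2E,6E,10E,12R)-12-hydroxy-11-(hydroxymethyl)-3,7,15-trimethylhexadeca-2,6,10,14-tetraen-1-yl]-6-methylcyclohexa-2,5-diene-1,4-dione | CC(C)=CC[C@@H](O)/C(=C/CC/C(C)=C/CC/C(C)=C/CC1=CC(=O)C=C(C)C1=O)CO | target

Total step count: 14.
Longest linear sequence: 9 steps (steps 3, 4, 5, 6, 7, 8, 12, 13, 14, from pent-3-yn-1-ol 4).

Steps most likely to fail

Step 11. The ylide may act as a base on the α-alkoxy ketone, which would erode the configuration at C4 or return ketone, and the olefination may not discriminate well between the two alkene geometries. The fallback sets out from 24 and comes back at 27. Ketone 24 is treated with the non-basic stabilised ylide Ph3P=CHCO2Et (CH2Cl2, rt), which should give, under thermodynamic-like control, the enoate ethyl (2E)-2-[(4R)-2,2-dimethyl-4-(3-methylbut-2-en-1-yl)-1,3-dioxan-5-ylidene]acetate F1. Reduction with i-Bu2AlH (CH2Cl2, −78 °C) gives the allylic alcohol (2E)-2-[(4R)-2,2-dimethyl-4-(3-methylbut-2-en-1-yl)-1,3-dioxan-5-ylidene]ethan-1-ol F2. MnO2 (CH2Cl2, rt) oxidises it to the enal (2E)-2-[(4R)-2,2-dimethyl-4-(3-methylbut-2-en-1-yl)-1,3-dioxan-5-ylidene]acetaldehyde F3, and methylenation with Ph3P=CH2 (THF, −78 °C), fast on an aldehyde, returns diene 27.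

Step 12. Hydroboration may not be fully site-selective on the diene, or protodeboronation and β-hydride elimination of the alkylpalladium may outrun transmetalation and reductive elimination. The fallback sets out from 27 (through borane 28) and comes back at 29. Borane 28 is oxidised (NaOH, H2O2) to the homoallylic alcohol (3E)-3-[(4R)-2,2-dimethyl-4-(3-methylbut-2-en-1-yl)-1,3-dioxan-5-ylidene]propan-1-ol F4, which can be purified from any regioisomer. Appel-type iodination (I2, PPh3, imidazole, CH2Cl2) gives the iodide (4R,5E)-5-(3-iodopropylidene)-2,2-dimethyl-4-(3-methylbut-2-en-1-yl)-1,3-dioxane F5. LiCl-assisted insertion of zinc dust (THF, 40 °C) gives the homoallylic alkylzinc iodide F6, and Negishi coupling with iodide 17 under PdCl2(DPEphos) (THF, rt) should give 29 with retention of the alkene geometry.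

Step 14. The acidic tetravalent cerium medium may oxidise or ionise the free allylic 1,3-diol before the arene is consumed. The fallback sets out from 29 and comes back at 31. Acetonide 29 is oxidised with (NH4)2Ce(NO3)6 (MeCN/H2O, 0 °C) while the diol is still masked, to the quinone acetonide 2-{(2E,6E)-9-[(4R,5E)-2,2-dimethyl-4-(3-methylbut-2-en-1-yl)-1,3-dioxan-5-ylidene]-3,7-dimethylnona-2,6-dien-1-yl}-6-methylcyclohexa-2,5-diene-1,4-dione F7. The acetal is then cleaved on the quinone with AcOH/H2O/THF at rt to give 31.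

Further compounds
F1 | step 11 | ethyl (2E)-2-[(4R)-2,2-dimethyl-4-(3-methylbut-2-en-1-yl)-1,3-dioxan-5-ylidene]acetate | CC(C)=CC[C@H]1OC(C)(C)OC/C1=C\C(=O)OCC
F2 | step 11 | (2E)-2-[(4R)-2,2-dimethyl-4-(3-methylbut-2-en-1-yl)-1,3-dioxan-5-ylidene]ethan-1-ol | CC(C)=CC[C@H]1OC(C)(C)OC/C1=C\CO
F3 | step 11 | (2E)-2-[(4R)-2,2-dimethyl-4-(3-methylbut-2-en-1-yl)-1,3-dioxan-5-ylidene]acetaldehyde | CC(C)=CC[C@H]1OC(C)(C)OC/C1=C\C=O
F4 | step 12 | (3E)-3-[(4R)-2,2-dimethyl-4-(3-methylbut-2-en-1-yl)-1,3-dioxan-5-ylidene]propan-1-ol | CC(C)=CC[C@H]1OC(C)(C)OC/C1=C\CCO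
F5 | step 12 | (4R,5E)-5-(3-iodopropylidene)-2,2-dimethyl-4-(3-methylbut-2-en-1-yl)-1,3-dioxane | CC(C)=CC[C@H]1OC(C)(C)OC/C1=C\CCI
F6 | step 12 | {(3E)-3-[(4R)-2,2-dimethyl-4-(3-methylbut-2-en-1-yl)-1,3-dioxan-5-ylidene]propyl}zinc iodide | CC(C)=CC[C@H]1OC(C)(C)OC/C1=C\CC[Zn]I
F7 | step 14 | 2-{(2E,6E)-9-[(4R,5E)-2,2-dimethyl-4-(3-methylbut-2-en-1-yl)-1,3-dioxan-5-ylidene]-3,7-dimethylnona-2,6-dien-1-yl}-6-methylcyclohexa-2,5-diene-1,4-dione | CC(C)=CC[C@H]1OC(C)(C)OC/C1=C\CC/C(C)=C/CC/C(C)=C/CC1=CC(=O)C=C(C)C1=O
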